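The catechol-side dioxane ring is read as a hidden syn-aldol. Its C2–C3 bond joins an aryloxyacetyl α-carbon to the carbonyl carbon of 3,4-dihydroxybenzaldehyde, and its O4–C4a bond ties the aldol oxygen to the arene carbon ortho to the ether oxygen O1. One copper-relay operation therefore makes the ring from a (2-iodoaryloxy)acetyl 7-azaindoline amide and the aldehyde: catalytic asymmetric aldol, then Ullmann etherification by the same metal onto the ortho C–I bond. The precursor is an acyclic iodoaryl ether amide carrying a masked aldehyde. Unmasking it allows the same annulation, with the antipodal ligand, to build the second dioxane ring, before global reduction and deallylation.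

Key step: step 5

Labels: arene A carries the propenol chain, arene B is the central arene, arene C is the catechol; "7-azaindolin-1-yl" means 2,3-dihydro-1H-pyrrolo[2,3-b]pyridin-1-yl; BTMG is 2-tert-butyl-1,1,3,3-tetramethylguanidine; Me4phen is 3,4,7,8-tetramethyl-1,10-phenanthroline.

Assumption: the sense of induction of the copper–bisphosphine aldol is taken by analogy with other α-heteroatom 7-azaindoline amides; (S,S)-Ph-BPE is written for the (2R,3S) adduct and (R,R)-Ph-BPE for the (2S,3R) adduct, and the two are exchanged should the analogy prove inverted.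

Step 1
Reactants: 1 7-azaindoline (2,3-dihydro-1H-pyrrolo[2,3-b]pyridine); 2 chloroacetyl chloride
Product: 3 2-chloro-1-(7-azaindolin-1-yl)ethan-1-one
Conditions: K2CO3, CH2Cl2/H2O, 0 °C → rt
Reagents that add atoms: none
Why: Schotten–Baumann N-acylation of the indoline nitrogen by the acid chloride is fast and leaves the alkyl chloride untouched.

Step 2
Reactants: 4 4-hydroxy-3-iodobenzaldehyde; 3 2-chloro-1-(7-azaindolin-1-yl)ethan-1-one
Product: 5 2-(4-formyl-2-iodophenoxy)-1-(7-azaindolin-1-yl)ethan-1-one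
Conditions: K2CO3, NaI (cat.), MeCN, 50 °C
Reagents that add atoms: none
Why: Williamson ether synthesis, in which the phenoxide displaces the activated α-chloro amide (Finkelstein iodide catalysis) while carbonate is too weak to enolise the amide.

Step 3
Reactants: 5 2-(4-formyl-2-iodophenoxy)-1-(7-azaindolin-1-yl)ethan-1-one
Product: 6 2-[4-(dimethoxymethyl)-2-iodophenoxy]-1-(7-azaindolin-1-yl)ethan-1-one
Conditions: HC(OMe)3, PPTS (cat.), MeOH, rt
Reagents that add atoms: trimethyl orthoformate, COC(OC)OC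
Why: Acid-catalysed acetalisation, driven by the orthoformate as water scavenger, masks the aldehyde so that 6 can act only as an aldol donor.

Step 4
Reactants: 7 3,4-dihydroxybenzaldehyde
Product: 8 3,4-bis(allyloxy)benzaldehyde
Conditions: allyl bromide, K2CO3, DMF, 50 °C
Reagents that add atoms: allyl bromide, C=CCBr
Why: Double Williamson O-allylation of the catechol gives ethers that should tolerate base, copper and hydride and leave under neutral palladium catalysis at the end.

Step 5
Reactants: 6 2-[4-(dimethoxymethyl)-2-iodophenoxy]-1-(7-azaindolin-1-yl)ethan-1-one; 8 3,4-bis(allyloxy)benzaldehyde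
Product: 10 [(2R,3S)-3-[3,4-bis(allyloxy)phenyl]-6-(dimethoxymethyl)-2,3-dihydro-1,4-benzodioxin-2-yl](7-azaindolin-1-yl)methanone (2,3-trans), via syn-aldol adduct 9 (not isolated)
Conditions: [Cu(MeCN)4]PF6 (10 mol%), (S,S)-Ph-BPE (12 mol%), BTMG (10 mol%), THF, −40 °C; then CuI (10 mol%), Me4phen (20 mol%), Cs2CO3, MeCN, −40 → 40 °C
Reagents that add atoms: none
Why: Monovalent copper carrying the bisphosphine binds the 7-azaindoline amide of 6 through pyridine nitrogen and carbonyl oxygen, so catalytic BTMG forms a (Z)-copper enolate that adds to the non-enolisable aldehyde 8 and forges the C2–C3 bond as syn-adduct 9 (direct catalytic asymmetric aldol of an α-heteroatom 7-azaindoline amide). Cs2CO3 and the phenanthroline then switch the metal to Ullmann-type etherification: the C3 alkoxide binds copper, the ortho C–I bond adds oxidatively to give a trivalent copper aryl alkoxide, and reductive elimination forms O4–C4a; the closest known reactions are intramolecular copper-catalysed O-arylations of secondary alcohols that give 1,4-benzodioxanes. The dioxane ring closes as a six-membered exo ring closure of the tethered alkoxide onto the iodinated arene carbon. Both stereocentres arise in the aldol under control of the chiral bisphosphine (the chelated enolate geometry gives syn, the ligand selects the aldehyde face); the etherification does not touch the C3–O bond, so syn becomes trans, and because C2 stays epimerisable beside the amide any anti adduct with the correct C3 configuration should converge on the same, more stable trans ring. The step needs donor/acceptor chemoselectivity, secured by the acetal mask in 6 and the lack of α-hydrogens in 8, and ring closure faster than retro-aldol, secured by the aryl iodide, the intramolecular six-ring closure and a second stage kept at or below 40 °C.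

Step 6
Reactants: 10 [(2R,3S)-3-[3,4-bis(allyloxy)phenyl]-6-(dimethoxymethyl)-2,3-dihydro-1,4-benzodioxin-2-yl](7-azaindolin-1-yl)methanone
Product: 11 (2R,3S)-3-[3,4-bis(allyloxy)phenyl]-2-(7-azaindolin-1-ylcarbonyl)-2,3-dihydro-1,4-benzodioxine-6-carbaldehyde
Conditions: PPTS (cat.), acetone/H2O, 40 °C
Reagents that add atoms: water, O
Why: Mild acid-catalysed acetal hydrolysis, the benzylic dimethyl acetal being far more labile than the amide, the allyl ethers or the dioxane ring.

Step 7
Reactants: 5 2-(4-formyl-2-iodophenoxy)-1-(7-azaindolin-1-yl)ethan-1-one; 12 methyl (triphenylphosphoranylidene)acetate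
Product: 13 methyl (E)-3-{3-iodo-4-[2-oxo-2-(7-azaindolin-1-yl)ethoxy]phenyl}acrylate
Conditions: toluene, 60 °C
Reagents that add atoms: none
Why: Wittig olefination with a stabilised ylide should give the (E)-enoate, and the neutral ylide does not enolise the amide.

Step 8
Reactants: 13 methyl (E)-3-{3-iodo-4-[2-oxo-2-(7-azaindolin-1-yl)ethoxy]phenyl}acrylate; 11 (2R,3S)-3-[3,4-bis(allyloxy)phenyl]-2-(7-azaindolin-1-ylcarbonyl)-2,3-dihydro-1,4-benzodioxine-6-carbaldehyde
Product: 15 methyl (E)-3-[(2S,3R)-2-(7-azaindolin-1-ylcarbonyl)-3-{(2R,3S)-2-(7-azaindolin-1-ylcarbonyl)-3-[3,4-bis(allyloxy)phenyl]-2,3-dihydro-1,4-benzodioxin-6-yl}-2,3-dihydro-1,4-benzodioxin-6-yl]acrylate (both dioxane rings trans), via syn-aldol adduct 14 (not isolated)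
Conditions: [Cu(MeCN)4]PF6 (10 mol%), (R,R)-Ph-BPE (12 mol%), BTMG (10 mol%), THF, −40 °C; then CuI (10 mol%), Me4phen (20 mol%), Cs2CO3, MeCN, −40 → 40 °C
Reagents that add atoms: none
Why: The same copper-relay annulation (direct asymmetric aldol of the 7-azaindoline amide, then intramolecular Ullmann-type O-arylation) with the antipodal ligand should set C2 and C3 of the second dioxane ring under catalyst control, the older stereocentres being remote, and close the ring onto the only aryl iodide, trans following from the syn adduct or from epimerisation at C2.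

Step 9
Reactants: 15 methyl (E)-3-[(2S,3R)-2-(7-azaindolin-1-ylcarbonyl)-3-{(2R,3S)-2-(7-azaindolin-1-ylcarbonyl)-3-[3,4-bis(allyloxy)phenyl]-2,3-dihydro-1,4-benzodioxin-6-yl}-2,3-dihydro-1,4-benzodioxin-6-yl]acrylate
Product: 17 (E)-3-[(2R,3R)-3-{(2S,3S)-3-[3,4-bis(allyloxy)phenyl]-2-(hydroxymethyl)-2,3-dihydro-1,4-benzodioxin-6-yl}-2-(hydroxymethyl)-2,3-dihydro-1,4-benzodioxin-6-yl]prop-2-en-1-ol, via dialdehyde 16 (not isolated)
Conditions: i-Bu2AlH, CH2Cl2, −78 → −20 °C; then MeOH, NaBH4, −20 → 0 °C; aq. potassium sodium tartrate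
Reagents that add atoms: none
Why: Hydride reduction in which i-Bu2AlH takes the enoate 1,2-selectively to the allylic alcohol and adds once to each N-acyl-7-azaindoline to give a chelated tetrahedral aluminate (in the manner of an N-methoxy-N-methyl amide), so that the α-aryloxy aldehydes are released only at the methanol quench, where NaBH4 should reduce them before C2 can epimerise.

Step 10
Reactants: 17 (E)-3-[(2R,3R)-3-{(2S,3S)-3-[3,4-bis(allyloxy)phenyl]-2-(hydroxymethyl)-2,3-dihydro-1,4-benzodioxin-6-yl}-2-(hydroxymethyl)-2,3-dihydro-1,4-benzodioxin-6-yl]prop-2-en-1-ol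
Product: 18 (E)-3-[(2R,3R)-3-{(2S,3S)-3-(3,4-dihydroxyphenyl)-2-(hydroxymethyl)-2,3-dihydro-1,4-benzodioxin-6-yl}-2-(hydroxymethyl)-2,3-dihydro-1,4-benzodioxin-6-yl]prop-2-en-1-ol (the target)
Conditions: Pd(PPh3)4 (5 mol%), morpholine, THF, rt
Reagents that add atoms: none
Why: Tsuji–Trost deallylation, in which zerovalent palladium ionises only the aryl allyl ethers (phenoxide leaving groups) and morpholine traps the allyl units, while the free cinnamyl alcohol should not ionise under these neutral conditions.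

Compound list
1 | 7-azaindoline (2,3-dihydro-1H-pyrrolo[2,3-b]pyridine) | C1Cc2cccnc2N1 | starting material
2 | chloroacetyl chloride | ClCC(=O)Cl | starting material
3 | 2-chloro-1-(7-azaindolin-1-yl)ethan-1-one | O=C(CCl)N1CCc2cccnc21 | intermediate
4 | 4-hydroxy-3-iodobenzaldehyde | O=Cc1ccc(O)c(I)c1 | starting material
5 | 2-(4-formyl-2-iodophenoxy)-1-(7-azaindolin-1-yl)ethan-1-one | O=Cc1ccc(OCC(=O)N2CCc3cccnc32)c(I)c1 | intermediate
6 | 2-[4-(dimethoxymethyl)-2-iodophenoxy]-1-(7-azaindolin-1-yl)ethan-1-one | COC(OC)c1ccc(OCC(=O)N2CCc3cccnc32)c(I)c1 | intermediate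
7 | 3,4-dihydroxybenzaldehyde | O=Cc1ccc(O)c(O)c1 | starting material
8 | 3,4-bis(allyloxy)benzaldehyde | O=Cc1ccc(OCC=C)c(OCC=C)c1 | intermediate
9 | (2R,3S)-3-[3,4-bis(allyloxy)phenyl]-2-[4-(dimethoxymethyl)-2-iodophenoxy]-3-hydroxy-1-(7-azaindolin-1-yl)propan-1-one (syn-aldol adduct) | COC(OC)c1ccc(O[C@@H](C(=O)N2CCc3cccnc32)[C@@H](O)c2ccc(OCC=C)c(OCC=C)c2)c(I)c1 | intermediate (not isolated)
10 | [(2R,3S)-3-[3,4-bis(allyloxy)phenyl]-6-(dimethoxymethyl)-2,3-dihydro-1,4-benzodioxin-2-yl](7-azaindolin-1-yl)methanone (trans) | COC(OC)c1ccc2c(c1)O[C@@H](c1ccc(OCC=C)c(OCC=C)c1)[C@H](C(=O)N1CCc3cccnc31)O2 | intermediate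
11 | (2R,3S)-3-[3,4-bis(allyloxy)phenyl]-2-(7-azaindolin-1-ylcarbonyl)-2,3-dihydro-1,4-benzodioxine-6-carbaldehyde (trans) | O=Cc1ccc2c(c1)O[C@@H](c1ccc(OCC=C)c(OCC=C)c1)[C@H](C(=O)N1CCc3cccnc31)O2 | intermediate
12 | methyl (triphenylphosphoranylidene)acetate | COC(=O)C=P(c1ccccc1)(c1ccccc1)c1ccccc1 | starting material
13 | methyl (E)-3-{3-iodo-4-[2-oxo-2-(7-azaindolin-1-yl)ethoxy]phenyl}acrylate | COC(=O)/C=C/c1ccc(OCC(=O)N2CCc3cccnc32)c(I)c1 | intermediate
14 | methyl (E)-3-[4-({(2S,3R)-1-(7-azaindolin-1-yl)-3-hydroxy-1-oxo-3-[(2R,3S)-2-(7-azaindolin-1-ylcarbonyl)-3-(3,4-bis(allyloxy)phenyl)-2,3-dihydro-1,4-benzodioxin-6-yl]propan-2-yl}oxy)-3-iodophenyl]acrylate (syn-aldol adduct) | COC(=O)/C=C/c1ccc(O[C@H](C(=O)N2CCc3cccnc32)[C@H](O)c2ccc3c(c2)O[C@@H](c2ccc(OCC=C)c(OCC=C)c2)[C@H](C(=O)N2CCc4cccnc42)O3)c(I)c1 | intermediate (not isolated)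
15 | methyl (E)-3-[(2S,3R)-2-(7-azaindolin-1-ylcarbonyl)-3-{(2R,3S)-2-(7-azaindolin-1-ylcarbonyl)-3-[3,4-bis(allyloxy)phenyl]-2,3-dihydro-1,4-benzodioxin-6-yl}-2,3-dihydro-1,4-benzodioxin-6-yl]acrylate | COC(=O)/C=C/c1ccc2c(c1)O[C@H](c1ccc3c(c1)O[C@@H](c1ccc(OCC=C)c(OCC=C)c1)[C@H](C(=O)N1CCc4cccnc41)O3)[C@@H](C(=O)N1CCc3cccnc31)O2 | intermediate
16 | (2R,3S)-3-[3,4-bis(allyloxy)phenyl]-6-[(2S,3R)-2-formyl-6-((E)-3-hydroxyprop-1-enyl)-2,3-dihydro-1,4-benzodioxin-3-yl]-2,3-dihydro-1,4-benzodioxine-2-carbaldehyde | OC/C=C/c1ccc2c(c1)O[C@H](c1ccc3c(c1)O[C@@H](c1ccc(OCC=C)c(OCC=C)c1)[C@H](C=O)O3)[C@@H](C=O)O2 | intermediate (not isolated)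
17 | (E)-3-[(2R,3R)-3-{(2S,3S)-3-[3,4-bis(allyloxy)phenyl]-2-(hydroxymethyl)-2,3-dihydro-1,4-benzodioxin-6-yl}-2-(hydroxymethyl)-2,3-dihydro-1,4-benzodioxin-6-yl]prop-2-en-1-ol | OC/C=C/c1ccc2c(c1)O[C@H](c1ccc3c(c1)O[C@@H](c1ccc(OCC=C)c(OCC=C)c1)[C@H](CO)O3)[C@@H](CO)O2 | intermediate
18 | (E)-3-[(2R,3R)-3-{(2S,3S)-3-(3,4-dihydroxyphenyl)-2-(hydroxymethyl)-2,3-dihydro-1,4-benzodioxin-6-yl}-2-(hydroxymethyl)-2,3-dihydro-1,4-benzodioxin-6-yl]prop-2-en-1-ol | OC/C=C/c1ccc2c(c1)O[C@H](c1ccc3c(c1)O[C@@H](c1ccc(O)c(O)c1)[C@H](CO)O3)[C@@H](CO)O2 | target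

Total steps: 10. Longest linear sequence: 8 steps (1, 2, 3, 5, 6, 8, 9, 10).

Steps most likely to fail

Step 5. The aldolate may revert (retro-aldol and re-addition) while it waits for ring closure in the warmer, basic second stage, eroding enantio- and diastereoselectivity, or the aldol may stall with the electron-rich aldehyde. The fallback sets out from 4 and returns to the route at 9; it sets the stereocentres with an auxiliary-controlled boron aldol and closes the ring in a separate operation. Compound 4 is alkylated with commercial (R)-4-benzyl-3-(chloroacetyl)oxazolidin-2-one (K2CO3, NaI, MeCN) to (R)-4-benzyl-3-[2-(4-formyl-2-iodophenoxy)acetyl]oxazolidin-2-one F1, which is masked (HC(OMe)3, PPTS, MeOH) as the dimethyl acetal imide F2. The Evans syn-aldol of F2 with 8 (Bu2BOTf, i-Pr2NEt, CH2Cl2, −78 → 0 °C; H2O2, pH 7 buffer) should give the (2R,3S)-syn aldol imide F3. Amide exchange with the aluminium amide of 1 (AlMe3, CH2Cl2, 0 °C → rt) then delivers 9 as an isolated compound. It is closed to 10 at room temperature with CuI, Me4phen and Cs2CO3 in MeCN, now without free aldehyde or amine base in the flask.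

Step 8. The activated amide already present in 11 may be enolised under the copper/base conditions, with epimerisation or β-elimination of the ring phenoxide, and the aldolate may again revert before ring closure. The fallback sets out from 4 and 11 and returns at 14. Compound 4 is alkylated with (S)-4-benzyl-3-(chloroacetyl)oxazolidin-2-one (K2CO3, NaI, MeCN) to (S)-4-benzyl-3-[2-(4-formyl-2-iodophenoxy)acetyl]oxazolidin-2-one F4. Wittig olefination with 12 (toluene, 60 °C) gives the (E)-enoate imide F5. Its preformed boron enolate (Bu2BOTf, i-Pr2NEt, CH2Cl2, −78 °C), which does not enolise the amide of 11, adds to 11 in an Evans syn-aldol to give the (2S,3R)-syn aldol imide F6. Amide exchange (AlMe3, 1, CH2Cl2) gives 14, isolated, which is closed to 15 with CuI, Me4phen and Cs2CO3 at room temperature.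

Step 9. The α-aryloxy aldehydes set free at the quench may epimerise at C2 or lose the ring phenoxide by β-elimination before borohydride reaches them, and the enoate may suffer partial conjugate reduction. The fallback sets out from 15 and returns at 17. Acid-promoted methanolysis of both N-acyl-7-azaindolines (HCl, MeOH, 50 °C; protonation at the pyridine nitrogen activates the amide) gives the trimethyl ester F7. i-Bu2AlH alone (CH2Cl2, −78 → 0 °C) then takes the three esters to the alcohols through aluminium hemiacetals, without a quench at the aldehyde stage, and gives 17.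

Further compounds
F1 | step 5 | (R)-4-benzyl-3-[2-(4-formyl-2-iodophenoxy)acetyl]oxazolidin-2-one | O=Cc1ccc(OCC(=O)N2[C@H](Cc3ccccc3)COC2=O)c(I)c1
F2 | step 5 | (R)-4-benzyl-3-{2-[4-(dimethoxymethyl)-2-iodophenoxy]acetyl}oxazolidin-2-one | COC(OC)c1ccc(OCC(=O)N2[C@H](Cc3ccccc3)COC2=O)c(I)c1
F3 | step 5 | (R)-4-benzyl-3-{(2R,3S)-3-[3,4-bis(allyloxy)phenyl]-2-[4-(dimethoxymethyl)-2-iodophenoxy]-3-hydroxypropanoyl}oxazolidin-2-one | COC(OC)c1ccc(O[C@@H](C(=O)N2[C@H](Cc3ccccc3)COC2=O)[C@@H](O)c2ccc(OCC=C)c(OCC=C)c2)c(I)c1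
F4 | step 8 | (S)-4-benzyl-3-[2-(4-formyl-2-iodophenoxy)acetyl]oxazolidin-2-one | O=Cc1ccc(OCC(=O)N2[C@@H](Cc3ccccc3)COC2=O)c(I)c1
F5 | step 8 | methyl (E)-3-(3-iodo-4-{2-oxo-2-[(S)-4-benzyl-2-oxooxazolidin-3-yl]ethoxy}phenyl)acrylate | COC(=O)/C=C/c1ccc(OCC(=O)N2[C@@H](Cc3ccccc3)COC2=O)c(I)c1
F6 | step 8 | methyl (E)-3-[4-({(2S,3R)-1-[(S)-4-benzyl-2-oxooxazolidin-3-yl]-3-hydroxy-1-oxo-3-[(2R,3S)-2-(7-azaindolin-1-ylcarbonyl)-3-(3,4-bis(allyloxy)phenyl)-2,3-dihydro-1,4-benzodioxin-6-yl]propan-2-yl}oxy)-3-iodophenyl]acrylate | COC(=O)/C=C/c1ccc(O[C@H](C(=O)N2[C@@H](Cc3ccccc3)COC2=O)[C@H](O)c2ccc3c(c2)O[C@@H](c2ccc(OCC=C)c(OCC=C)c2)[C@H](C(=O)N2CCc4cccnc42)O3)c(I)c1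
F7 | step 9 | methyl (2S,3R)-3-{(2R,3S)-3-[3,4-bis(allyloxy)phenyl]-2-(methoxycarbonyl)-2,3-dihydro-1,4-benzodioxin-6-yl}-6-[(E)-3-methoxy-3-oxoprop-1-enyl]-2,3-dihydro-1,4-benzodioxine-2-carboxylate | COC(=O)/C=C/c1ccc2c(c1)O[C@H](c1ccc3c(c1)O[C@@H](c1ccc(OCC=C)c(OCC=C)c1)[C@H](C(=O)OC)O3)[C@@H](C(=O)OC)O2
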